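**Retrosynthetic overview**

1. Target 10 is 5,7-dihydroxy-2-tridecyl-4H-chromen-4-one. The strategy rests on the pyranone ring (ring B): C2 is the β-carbon of the vinylogous ester O1–C2=C3–C4=O and carries nothing but a saturated C13 chain.
2. The C2–C1' bond is therefore cut to the 2-unsubstituted chromone 5 and the tridecyl nucleophile 7. Copper/Me3SiCl conjugate addition gives silyl enol ether 8, and a Saegusa–Ito oxidation puts the C2=C3 bond back.
3. Ring B of 5 is cut at O1–C2 to enaminone 4, whose C2 carbon comes from the formamide acetal 3 and the acetyl group of ketone 2.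
4. Ring order: ring A (the benzene ring) is bought with 1, ring B is closed in step 3, and no further ring is formed. The 5- and 7-OH are carried as benzyl ethers and freed last by hydrogenolysis.

Key step: step 5

Assumption: the SMILES has no stereocentre, so the target is the achiral chromone; benzyl ethers are used for the two phenols because they tolerate the aqueous HCl of the ring closure, Me3SiCl with the Grignard reagent, and Pd(OAc)2.

**Route**

Step 1
Reactants: 1 2,4,6-trihydroxyacetophenone
Product: 2 1-[2,4-bis(benzyloxy)-6-hydroxyphenyl]ethan-1-one
Conditions: BnBr (2.05 equiv), K2CO3 (2.2 equiv), DMF, 0 °C → rt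
Reagents that add atoms: benzyl bromide, BrCc1ccccc1
Why: Williamson etherification in which the para OH and one ortho OH are alkylated, while the remaining ortho OH is held in a hydrogen bond to the acetyl carbonyl and should stay free with two equivalents of benzyl bromide.

Step 2
Reactants: 2 1-[2,4-bis(benzyloxy)-6-hydroxyphenyl]ethan-1-one; 3 N,N-dimethylformamide dimethyl acetal
Product: 4 (E)-1-[2,4-bis(benzyloxy)-6-hydroxyphenyl]-3-(dimethylamino)prop-2-en-1-one
Conditions: 3 (3 equiv), toluene, 95 °C
Reagents that add atoms: none
Why: Enaminone formation by condensation of the acetyl CH3 with the amide acetal, in which the enol of the aryl methyl ketone attacks the methoxy-iminium ion from 3 and two molecules of methanol are lost to give the conjugated E-enaminone.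

Step 3
Reactants: 4 (E)-1-[2,4-bis(benzyloxy)-6-hydroxyphenyl]-3-(dimethylamino)prop-2-en-1-one
Product: 5 5,7-bis(benzyloxy)-4H-chromen-4-one
Conditions: conc. aqueous HCl, CH2Cl2, 40 °C; then aqueous NaHCO3
Reagents that add atoms: none
Why: Enaminone-to-chromone cyclization, an acid-promoted 6-endo-trig oxa-Michael addition of the phenol to the protonated enaminone followed by loss of dimethylamine, under which aryl benzyl ethers are inert.

Step 4
Reactants: 6 1-bromotridecane
Product: 7 tridecylmagnesium bromide (THF solution, titrated and used directly)
Conditions: Mg turnings, I2 (crystal), THF, gentle reflux → rt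
Reagents that add atoms: magnesium, [Mg]
Why: Grignard reagent formation by insertion of magnesium into the primary C–Br bond.

Step 5
Reactants: 5 5,7-bis(benzyloxy)-4H-chromen-4-one; 7 tridecylmagnesium bromide
Product: 8 racemic 5,7-bis(benzyloxy)-2-tridecyl-4-(trimethylsilyloxy)-2H-chromene
Conditions: CuBr·SMe2 (0.2 equiv), Me3SiCl (2.5 equiv), THF, −78 °C, slow addition of 7 (1.5 equiv), → −40 °C; Et3N, then cold aqueous NaHCO3; used crude
Reagents that add atoms: chlorotrimethylsilane, C[Si](C)(C)Cl
Why: Transmetalation of 7 to monovalent copper gives a tridecylcopper species that binds the C2=C3 bond of 5 while Me3SiCl activates the C4 carbonyl; reductive elimination from the trivalent copper intermediate forms the C2–C1' bond, the enolate oxygen is silylated, and monovalent copper is released for the next turnover. The closest known reaction type is the Me3SiCl-accelerated, copper-catalysed conjugate addition of Grignard reagents to enones and chromones with in situ silyl trapping. No ring is closed, and the pyran ring stays intact because O-silylation stops the β-aryloxy enolate from opening by E1cB loss of the phenoxide. The new stereocentre at C2 is formed with no controlling element, so 8 is racemic, which does not matter because C2 becomes sp2 again in step 6. The step needs 1,4- over 1,2-addition: the soft organocopper reagent, the low temperature and the silyl activation direct the chain to C2, the only unsubstituted β-position, and the two benzyloxy donors further lower the electrophilicity of C4 itself.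

Step 6
Reactants: 8 racemic 5,7-bis(benzyloxy)-2-tridecyl-4-(trimethylsilyloxy)-2H-chromene
Product: 9 5,7-bis(benzyloxy)-2-tridecyl-4H-chromen-4-one
Conditions: Pd(OAc)2 (1.1 equiv), MeCN–CH2Cl2 (2:1), rt
Reagents that add atoms: none
Why: Saegusa–Ito oxidation in which divalent palladium takes over the enolate from silicon to give a C3-bound palladium enolate, and syn β-hydride elimination of the C2–H, the only β-hydrogen, restores the C2=C3 bond, removes the racemic stereocentre and leaves zerovalent palladium.

Step 7
Reactants: 9 5,7-bis(benzyloxy)-2-tridecyl-4H-chromen-4-one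
Product: 10 5,7-dihydroxy-2-tridecyl-4H-chromen-4-one
Conditions: H2 (1 atm), 10% Pd on carbon (Pd/C), EtOAc–MeOH (1:1), rt, stopped at full debenzylation
Reagents that add atoms: none
Why: Hydrogenolysis of the two aryl benzyl ethers, which should be much faster than reduction of the C2=C3 bond because that bond is part of a vinylogous ester in a pseudo-aromatic pyranone ring.

**Compound list**

1 | 2,4,6-trihydroxyacetophenone | CC(=O)c1c(O)cc(O)cc1O | starting material
2 | 1-[2,4-bis(benzyloxy)-6-hydroxyphenyl]ethan-1-one | CC(=O)c1c(O)cc(OCc2ccccc2)cc1OCc1ccccc1 | intermediate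
3 | N,N-dimethylformamide dimethyl acetal | COC(OC)N(C)C | starting material
4 | (E)-1-[2,4-bis(benzyloxy)-6-hydroxyphenyl]-3-(dimethylamino)prop-2-en-1-one | CN(C)/C=C/C(=O)c1c(O)cc(OCc2ccccc2)cc1OCc1ccccc1 | intermediate
5 | 5,7-bis(benzyloxy)-4H-chromen-4-one | O=c1ccoc2cc(OCc3ccccc3)cc(OCc3ccccc3)c12 | intermediate
6 | 1-bromotridecane | CCCCCCCCCCCCCBr | starting material
7 | tridecylmagnesium bromide | CCCCCCCCCCCCC[Mg]Br | intermediate
8 | racemic 5,7-bis(benzyloxy)-2-tridecyl-4-(trimethylsilyloxy)-2H-chromene | CCCCCCCCCCCCCC1C=C(O[Si](C)(C)C)c2c(OCc3ccccc3)cc(OCc3ccccc3)cc2O1 | intermediate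
9 | 5,7-bis(benzyloxy)-2-tridecyl-4H-chromen-4-one | CCCCCCCCCCCCCc1cc(=O)c2c(OCc3ccccc3)cc(OCc3ccccc3)cc2o1 | intermediate
10 | 5,7-dihydroxy-2-tridecyl-4H-chromen-4-one | CCCCCCCCCCCCCc1cc(=O)c2c(O)cc(O)cc2o1 | target

**Step count**

Total steps: 7. Longest linear sequence: 6 (steps 1, 2, 3, 5, 6, 7); step 4 is a one-step side branch.

**Steps most likely to fail**

Step 5. What may go wrong: the electron-rich, doubly alkoxylated chromone may react slowly, so that 1,2-addition at C4 or opening of the unsilylated enolate by phenoxide loss competes with the wanted 1,4-addition. Fallback: the chain is brought in as an acyl group. Starting from 2, O-acylation with tetradecanoyl chloride (pyridine, DMAP, CH2Cl2) should give 2-acetyl-3,5-bis(benzyloxy)phenyl tetradecanoate F1. LiN(SiMe3)2 in THF (−78 → 0 °C) should then bring about the Baker–Venkataraman acyl shift to 1-[2,4-bis(benzyloxy)-6-hydroxyphenyl]hexadecane-1,3-dione F2. Cyclodehydration with catalytic p-TsOH in warm toluene should close the pyranone ring, and the route is rejoined at 9.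

Step 6. What may go wrong: protodesilylation of the labile silyl enol ether by the acetic acid that is released may outrun palladation, so that the saturated ketone accumulates instead of the chromone. Fallback: starting from 8, the silyl group is removed on purpose (1 M HCl, THF, 0 °C) to give racemic 5,7-bis(benzyloxy)-2-tridecylchroman-4-one F3. This ketone is then dehydrogenated with catalytic I2 in DMSO at 110 °C (α-iodination at C3, loss of HI, DMSO as terminal oxidant), and the route is rejoined at 9.

Step 7. What may go wrong: hydrogenation of the C2=C3 bond may compete once the benzyl groups are gone, or cleavage of the 5-O-benzyl group next to the carbonyl may stall. Fallback: a non-reductive Lewis acid debenzylation. Starting from 9, BCl3 with pentamethylbenzene as benzyl cation scavenger (CH2Cl2, −78 → 0 °C, methanol quench) should give 10 directly; this fallback passes through no new compound (F0).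

**Further compounds**

F1 | step 5 | 2-acetyl-3,5-bis(benzyloxy)phenyl tetradecanoate | CCCCCCCCCCCCCC(=O)Oc1cc(OCc2ccccc2)cc(OCc2ccccc2)c1C(C)=O
F2 | step 5 | 1-[2,4-bis(benzyloxy)-6-hydroxyphenyl]hexadecane-1,3-dione | CCCCCCCCCCCCCC(=O)CC(=O)c1c(O)cc(OCc2ccccc2)cc1OCc1ccccc1
F3 | step 6 | racemic 5,7-bis(benzyloxy)-2-tridecylchroman-4-one | CCCCCCCCCCCCCC1CC(=O)c2c(OCc3ccccc3)cc(OCc3ccccc3)cc2O1
F0 | step 7 | none | none
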